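We count per hour and per catalyst, in this flask:

substrate 0.23 M; reagent 3.00 equiv; free catalyst 5.5 mol%

- the form that holds most of the catalyst when 30% of the substrate are converted (catalyst intermediate / free catalyst)
- its share of the catalyst then
- apparent order in reagent when 30% of the substrate are converted (percent change of the rate of making target for one percent more reagent charged)
- apparent order in free catalyst when 30% of the substrate are converted (percent change of the rate of making target for one percent more free catalyst charged)

    2 substrate → self-condensation product (k1 = 0.028 M⁻¹ h⁻¹)
    substrate + free catalyst ⇌ free catalyst + open intermediate (K2 = 2.2, k2 = 2.9 M⁻¹ h⁻¹)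
    reagent + catalyst intermediate → free catalyst + target (k3 = 0.82 M⁻¹ h⁻¹)
    free catalyst + open intermediate ⇌ catalyst intermediate (K4 = 85 M⁻¹, k4 = 7.0 M⁻¹ h⁻¹)

Substrate becomes open intermediate on free catalyst (rate constant k2) or condenses with itself (k1). Free catalyst catches open intermediate as catalyst intermediate (k4, equilibrium constant K4), and reagent turns that into target and free catalyst (k3). Two rates stand against each other: capture per free catalyst, κ = k4[open intermediate], and leaving per catalyst intermediate, w = k3[reagent] + k4/K4, which is 0.648 h⁻¹ with reagent as charged.

For κ we replace curves by their means. With substrate at its mean and the catalyst counted as free, the catalyst route takes 77.0% of the 0.0690 M of substrate lost, in about 7.41 h. That makes 0.0531 M of open intermediate. Catalyst intermediate, at half its end value on average, carries 0.00967 M on to target, leaving 0.0435 M, so κ is 0.304 h⁻¹.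

The capture ratio ρ, catalyst intermediate over free catalyst, is then κ/w = 0.469. It may be used at that moment, since the forms balance within 1/(w+κ) = 1.05 h, shorter than 7.41 h. The resting state is free catalyst, with a share of 1/(1+ρ) = 68.1%. The rate goes as k3[reagent]·[catalyst]·κ/(w+κ), so at fixed κ the order in reagent is 0.406 and in catalyst 1.00.

The forecast gives free catalyst at 71%, with orders 0.42 and 1.25, the latter above ours, holding that “more catalyst beats self-condensation”. The simulation gives free catalyst at 72.6%, with orders 0.41 and 1.1.

In this flask at that conversion, catalyst intermediate over free catalyst reads 0.378, less than our ρ of 0.469, so with w as reckoned κ comes to 0.245 h⁻¹, not our 0.304 h⁻¹. In the flask with twice the reagent, holding κ and raising w to 1.21 h⁻¹ puts the factor on the rate at 1.26, and the run reads 1.25.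

Its constants were set for the occasion, and the outcome is calculated.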